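**Remark on the chemistry:** the target has no stereogenic centre, axis or configurationally defined double bond, so no stereocontrol is needed; the amidine is drawn as the NH–C=N tautomer of the given SMILES, and 2,3,4-trimethoxyphenol (10) and 1-methylimidazolidine-2,4,5-trione (15) are taken as catalogue compounds.

## The problem

Naamidine F (19) is a fully substituted 2-aminoimidazole. N1 carries methyl, the C2 nitrogen is part of an amidine with C4 of a 1-methylimidazole-2,5-dione (dehydrohydantoin), C4 carries a 4-methoxybenzyl group, and C5 carries a methylene that ends on C5 of a 2,3-dimethoxy-1,4-benzoquinone. With no stereogenic element, the problem is connectivity, regiochemistry and timing of functional groups. Two different arylmethyl groups must sit on C4 and C5 in a fixed relation to the N1 methyl group. The quinone is an oxidant and a Michael acceptor with two vinylogous-ester methoxy groups. It cannot coexist with a free 2-aminoimidazole, with organometallics or with the hot silylating conditions needed for the amidine, so it must appear last, under conditions that spare an anisole ring, an electron-rich imidazole and an acyl amidine. The dehydrohydantoin amidine is itself labile to nucleophiles and aqueous base and must follow all C–C bond construction.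

The feature that opens a short solution is the C5–CH2–aryl unit. Imidazole C5 is the β-carbon of a cyclic ene-guanidine (N3=C2(NH2)–N1 conjugated with C4=C5), hence a carbon nucleophile when it bears hydrogen. The exocyclic CH2 is a single carbon at the formaldehyde oxidation level. It sits on quinone C5, ortho to the C4 carbonyl, that is, ortho to a phenolic oxygen in the reduced ring, which is the retron of an o-quinone methide. In addition, the 2,3-dimethoxy-1,4-benzoquinone ring has a mirror plane through the midpoints of C2–C3 and C5–C6, so C5 and C6 are equivalent; a 2,3,4-trimethoxyphenol substituted at either free CH therefore leads to the same quinone.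

## Retrosynthesis

**19 ⇒ 18.** No skeletal bond is cut. The quinone carbonyls C1=O and C4=O are traced back to the phenolic OH and the para methoxy group of 18. A free phenol is preferred over the usual tetramethoxybenzene precursor because it is oxidised far more easily than the anisole ring or the heterocycles, so a mild two-electron oxidant in water at 0 °C should suffice. 18 is the target without its most reactive group. The forward step must be chemoselective and free of base.

**18 ⇒ 14 + 15.** The exocyclic N–C4 bond of the dehydrohydantoin (the amidine C–N bond) is cut. Building the five-membered ring stepwise on the amine would cost extra steps, whereas 15 delivers the whole ring in one condensation. The forward reaction asks a weakly nucleophilic guanidine-type NH2 to attack the imide carbonyl C4 of 15, which needs silyl activation. It is placed after the C–C coupling because the acyl amidine would drain electron density from imidazole C5.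

**14 ⇒ 9 + 11 + 10 (key disconnection).** Both bonds of the bridging CH2 are cut: imidazole C5–CH2 and CH2–aryl C6. Cutting only one of them would need a prefunctionalised, protected benzyl electrophile or a metallated aminoimidazole. The double cut turns the CH2 into formaldehyde 11 and leaves a trisubstituted aminoimidazole 9 with a free C5–H and the catalogue phenol 10. In the forward direction 10 and 11 are first joined through a secondary-amine shuttle as Mannich base 12, which releases o-quinone methide 13 for capture by C5 of 9. The step must deliver C-alkylation over N-alkylation. The precursor 9 has twelve carbons and one benzyl group; the product 14 has the complete carbon skeleton of the target apart from the hydantoin.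

**9 ⇒ 5 + 6.** The ring bonds N1–C2 and N3–C4 are cut. The α-(methylamino)ketone/cyanamide condensation fixes the regiochemistry by construction: the amine nitrogen becomes N1, the ketone carbon becomes C4, and the sarcosine CH2 becomes the free C5–H. The sequence passes through the amine salt 7 and the ketoguanidine 8.

**5 ⇒ 3 + 4; 3 ⇒ 1 + 2.** The C(=O)–CH2Ar bond is cut. A Weinreb amide of N-Boc-sarcosine (1) accepts the benzylic Grignard reagent 4 once and stops at the ketone. All inputs are commercial.

## Roads not taken

**Alternative 1:** the obvious plan. The imidazole is closed with both benzyl groups already in place and the quinone masked as a tetramethoxybenzene. The cut is N1–C2/N3–C4 of a 4,5-dibenzyl ring. N-Boc-N-methyl-3-(2,3,4,5-tetramethoxyphenyl)alanine A1 would be taken through the sequence of steps 1–3 to the dibenzyl aminoimidazole A2, condensed with 15 to A3, and oxidised with ceric ammonium nitrate. The chosen plan is better on three counts: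
- A1 is not available and needs its own multistep synthesis from a non-commodity tetramethoxybenzaldehyde, including a stereocentre that is later destroyed.
- The one-electron oxidant must discriminate between a tetramethoxyarene, an anisole and an electron-rich imidazole amidine without a phenol handle.
- The quinone precursor is carried through every step instead of entering two steps from the end.

**Alternative 2:** alkyne–amine–aldehyde coupling followed by propargylguanidine hydroamination. The cut is N3–C4 of the ring plus the three bonds at the propargylic carbon. 2-(2,3,4,5-Tetramethoxyphenyl)acetaldehyde A4, N-allylmethylamine and 4-ethynylanisole would give propargylamine A5. Deallylation, guanylation and 5-exo-dig hydroamination with isomerisation would lead to A2 again. The multicomponent step builds an acyclic precursor, not the core. A4 is an enolisable, electron-rich arylacetaldehyde that must be made and is a poor partner in such couplings. An N-protecting group has to be put on and taken off, and the route inherits the endgame of Alternative 1.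

**Alternative 3:** decarboxylative radical alkylation of the intact quinone. The cut is CH2–C5 of the quinone. The imidazol-5-ylacetic acid A6 would be oxidised (silver/persulfate or Kolbe-type electrolysis) in the presence of commercial 2,3-dimethoxy-1,4-benzoquinone, whose two free positions are equivalent. The quinone would enter intact and no final oxidation would be needed. However:
- The oxidants that trigger decarboxylation also attack the ene-amidine and the anisylic CH2.
- The (2-aminoimidazol-5-yl)methyl radical is oxidised to an azafulvenium cation more easily than it adds to the quinone.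
- The monoalkylated quinone still has a free position for a second alkylation.
- A6 needs a longer run-up from an N-methylaspartic acid building block than 9 does from sarcosine.

Key step: step 4

## Route

**Step 1**
Reactants: 1 N-(tert-butoxycarbonyl)sarcosine; 2 N,O-dimethylhydroxylamine hydrochloride
Product: 3 tert-butyl N-{2-[methoxy(methyl)amino]-2-oxoethyl}-N-methylcarbamate
Conditions: CDI (1.1 equiv), CH2Cl2, 0 °C to rt; then 2 (1.2 equiv), rt
Reagents that add atoms: none
Why: Weinreb amide formation through the acyl imidazolide; the imidazole released serves as base for the hydrochloride, and the substrate has no stereocentre to racemise.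

**Step 2**
Reactants: 3 tert-butyl N-{2-[methoxy(methyl)amino]-2-oxoethyl}-N-methylcarbamate; 4 4-methoxybenzylmagnesium chloride (THF solution)
Product: 5 tert-butyl N-[3-(4-methoxyphenyl)-2-oxopropyl]-N-methylcarbamate
Conditions: 4 (1.5 equiv), THF, −78 to 0 °C; aq. NH4Cl
Reagents that add atoms: none
Why: Weinreb ketone synthesis; the chelated tetrahedral magnesium adduct should prevent over-addition and keeps the doubly activated benzylic ketone masked until the quench.

**Step 3**
Reactants: 5 tert-butyl N-[3-(4-methoxyphenyl)-2-oxopropyl]-N-methylcarbamate; 6 cyanamide
Product: 9 4-[(4-methoxyphenyl)methyl]-1-methyl-1H-imidazol-2-amine, via aminoketone hydrochloride 7 (not isolated), via ketoguanidine 8 (not isolated)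
Conditions: 4 M HCl/dioxane, rt, evaporate; then 6 (3 equiv), H2O/EtOH, pH 4.5 (NaOH), 95 °C; NaOH to pH 11
Reagents that add atoms: none
Why: Acidolytic Boc removal, then the classical α-aminoketone/cyanamide cyclocondensation (Marckwald-type 2-aminoimidazole synthesis): the secondary amine of 7 adds to cyanamide to give 8, whose NH2 condenses with the ketone; the amine nitrogen becomes N1 and the ketone carbon C4, so C5 necessarily stays unsubstituted.

**Step 4**
Reactants: 9 4-[(4-methoxyphenyl)methyl]-1-methyl-1H-imidazol-2-amine; 10 2,3,4-trimethoxyphenol; 11 formaldehyde (as paraformaldehyde)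
Product: 14 6-({2-amino-4-[(4-methoxyphenyl)methyl]-1-methyl-1H-imidazol-5-yl}methyl)-2,3,4-trimethoxyphenol, via Mannich base 12 (not isolated), via o-quinone methide 13 (not isolated)
Conditions: 10 (1.3 equiv), 11 (1.15 equiv), morpholine (1.2 equiv), n-BuOH, 90 °C; then 9 (1.0 equiv), 115 °C, Ar
Reagents that add atoms: none
Why: Proposed new method: morpholine and formaldehyde aminomethylate 10 at C6, its only position ortho to OH (phenolic Mannich reaction), which binds all formaldehyde as 12 before 9 is admitted; above about 100 °C 12 should lose morpholine by the proton-transfer/retro-Michael path typical of phenolic Mannich bases to give 13, and C5 of 9, the β-carbon of the ene-guanidine N3=C2(NH2)–N1/C4=C5, adds to the exocyclic methylene of 13 in a 1,4-addition driven by rearomatisation of the phenol, after which loss of H-5 restores the imidazole. The closest known reaction types are the thermal C-alkylation of indoles, 6-aminouracils and enaminones by phenolic Mannich bases through o-quinone methides (including three-component Betti-type variants) and the C-hydroxyalkylation of 2-aminoimidazoles by aldehydes; the new element is their combination on a 2-aminoimidazole with formaldehyde. No ring is closed and no stereocentre is formed. The selectivity needed is C5 over the exocyclic NH2 and N3 of 9: adducts at nitrogen are themselves Mannich bases that should revert to 13 under the conditions, whereas the C–C adduct with two aromatic rings is the thermodynamic sink, and C4 is blocked so C5 is the only nucleophilic C–H. Methylene-bridged self-coupling of 9 is suppressed because no free formaldehyde remains after the first stage, and a second alkylation at carbon is impossible because 14 has no enaminic C–H left. The position of attack on the arene is fixed as ortho by the quinone-methide mechanism and would be immaterial anyway, since substitution at either free CH of 10 leads to the same quinone in step 6.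

**Step 5**
Reactants: 14 6-({2-amino-4-[(4-methoxyphenyl)methyl]-1-methyl-1H-imidazol-5-yl}methyl)-2,3,4-trimethoxyphenol; 15 1-methylimidazolidine-2,4,5-trione (1-methylparabanic acid)
Product: 18 4-({5-[(2-hydroxy-3,4,5-trimethoxyphenyl)methyl]-4-[(4-methoxyphenyl)methyl]-1-methyl-1H-imidazol-2-yl}amino)-1-methyl-1H-imidazole-2,5-dione, via silyl imidate 16 (not isolated), via aryl silyl ether 17 (not isolated)
Conditions: 15 (1.5 equiv), BSA (4 equiv), MeCN, 80 °C; then 14, PhMe, 110 °C; MeOH/H2O work-up
Reagents that add atoms: none
Why: N,O-Bis(trimethylsilyl)acetamide turns the N3–H/C4=O lactam of 15 into silyl imidate 16 and protects the phenol; the exocyclic nitrogen of the aminoimidazole adds to C4 of 16 and silanolate leaves (addition–elimination to the amidine), a condensation established for 2-amino-1-methyl-4,5-dibenzylimidazoles bearing free phenols; the work-up cleaves the silyl ether of 17.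

**Step 6**
Reactants: 18 4-({5-[(2-hydroxy-3,4,5-trimethoxyphenyl)methyl]-4-[(4-methoxyphenyl)methyl]-1-methyl-1H-imidazol-2-yl}amino)-1-methyl-1H-imidazole-2,5-dione
Product: 19 naamidine F, 4-({5-[(4,5-dimethoxy-3,6-dioxocyclohexa-1,4-dien-1-yl)methyl]-4-[(4-methoxyphenyl)methyl]-1-methyl-1H-imidazol-2-yl}amino)-1-methyl-1H-imidazole-2,5-dione
Conditions: PhI(OAc)2 (1.1 equiv), MeCN/H2O 2:1, 0 °C
Reagents that add atoms: water, O
Why: Hypervalent-iodine oxidative demethylation of a 4-methoxyphenol: ligand exchange at iodine, two-electron oxidation, capture of the methoxy-bearing para carbon by water and loss of methanol give the 1,4-benzoquinone; the free phenol is the most easily oxidised site, so the anisole ring, the imidazole and the acyl amidine should be spared.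

## Compound list

1 | N-(tert-butoxycarbonyl)sarcosine | CN(CC(=O)O)C(=O)OC(C)(C)C | starting material
2 | N,O-dimethylhydroxylamine hydrochloride | CNOC.Cl | starting material
3 | tert-butyl N-{2-[methoxy(methyl)amino]-2-oxoethyl}-N-methylcarbamate | CON(C)C(=O)CN(C)C(=O)OC(C)(C)C | intermediate
4 | 4-methoxybenzylmagnesium chloride | COc1ccc(C[Mg]Cl)cc1 | starting material
5 | tert-butyl N-[3-(4-methoxyphenyl)-2-oxopropyl]-N-methylcarbamate | COc1ccc(CC(=O)CN(C)C(=O)OC(C)(C)C)cc1 | intermediate
6 | cyanamide | NC#N | starting material
7 | 1-(4-methoxyphenyl)-3-(methylamino)propan-2-one hydrochloride | CNCC(=O)Cc1ccc(OC)cc1.Cl | intermediate (not isolated)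
8 | 1-[3-(4-methoxyphenyl)-2-oxopropyl]-1-methylguanidine | CN(CC(=O)Cc1ccc(OC)cc1)C(N)=N | intermediate (not isolated)
9 | 4-[(4-methoxyphenyl)methyl]-1-methyl-1H-imidazol-2-amine | COc1ccc(Cc2cn(C)c(N)n2)cc1 | intermediate
10 | 2,3,4-trimethoxyphenol | COc1ccc(O)c(OC)c1OC | starting material
11 | formaldehyde (paraformaldehyde) | C=O | starting material
12 | 2,3,4-trimethoxy-6-(morpholin-4-ylmethyl)phenol | COc1cc(CN2CCOCC2)c(O)c(OC)c1OC | intermediate (not isolated)
13 | 2,3,4-trimethoxy-6-methylidenecyclohexa-2,4-dien-1-one | C=C1C=C(OC)C(OC)=C(OC)C1=O | intermediate (not isolated)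
14 | 6-({2-amino-4-[(4-methoxyphenyl)methyl]-1-methyl-1H-imidazol-5-yl}methyl)-2,3,4-trimethoxyphenol | COc1ccc(Cc2nc(N)n(C)c2Cc2cc(OC)c(OC)c(OC)c2O)cc1 | intermediate
15 | 1-methylimidazolidine-2,4,5-trione | CN1C(=O)NC(=O)C1=O | starting material
16 | 1-methyl-4-[(trimethylsilyl)oxy]-1H-imidazole-2,5-dione | CN1C(=O)N=C(O[Si](C)(C)C)C1=O | intermediate (not isolated)
17 | O-trimethylsilyl ether of 18 | COc1ccc(Cc2nc(NC3=NC(=O)N(C)C3=O)n(C)c2Cc2cc(OC)c(OC)c(OC)c2O[Si](C)(C)C)cc1 | intermediate (not isolated)
18 | 4-({5-[(2-hydroxy-3,4,5-trimethoxyphenyl)methyl]-4-[(4-methoxyphenyl)methyl]-1-methyl-1H-imidazol-2-yl}amino)-1-methyl-1H-imidazole-2,5-dione | COc1ccc(Cc2nc(NC3=NC(=O)N(C)C3=O)n(C)c2Cc2cc(OC)c(OC)c(OC)c2O)cc1 | intermediate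
19 | naamidine F | COC1=C(OC)C(=O)C(Cc2c(Cc3ccc(OC)cc3)nc(NC3=NC(=O)N(C)C3=O)n2C)=CC1=O | target

## Step count and risk

Total step count: 6. Longest linear sequence: 6 (steps 1–6, from 1); 10, 11 and 15 enter as purchased components.

**Step 4 (key step, proposed new method).** Most likely failure: alkylation at the exocyclic nitrogen or N3 that does not revert at a temperature the aminoimidazole tolerates, or sluggish thermal release of the quinone methide, leaving time for methylene transfer and self-coupling of the aminoimidazole. The fallback uses known reaction types and sets out from 9 and 10. Magnesium-mediated ortho-formylation of 10 (MgCl2, Et3N, paraformaldehyde) should give 2-hydroxy-3,4,5-trimethoxybenzaldehyde F1. Hydroxyalkylation of 9 at C5 by this aldehyde under neutral conditions should give {2-amino-4-[(4-methoxyphenyl)methyl]-1-methyl-1H-imidazol-5-yl}(2-hydroxy-3,4,5-trimethoxyphenyl)methanol F2 (racemic). Ionic hydrogenation (Et3SiH, TFA) of the doubly activated benzylic hydroxyl returns to the route at 14.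

**Step 6.** Most likely failure: oxidation of the ene-amidine in competition with the phenol, or loss of a benzylic proton from the oxidised phenol (quinone-methide formation toward the imidazole) instead of capture by water at the para carbon. The fallback sets out from 18. Controlled-potential anodic oxidation in methanol with 2,6-lutidine (graphite anode), held below the potential of the heterocycle, should give the quinone monoketal 4-({5-[(3,3,4,5-tetramethoxy-6-oxocyclohexa-1,4-dien-1-yl)methyl]-4-[(4-methoxyphenyl)methyl]-1-methyl-1H-imidazol-2-yl}amino)-1-methyl-1H-imidazole-2,5-dione F3. This is isolated and hydrolysed with dilute aqueous acetic acid, returning at 19.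

**Step 5.** Most likely failure: slow amidine formation because of the low nucleophilicity of the guanidine-type nitrogen, with acylation at ring N3 or opening of the trione ring by attack at the wrong carbonyl. The fallback sets out from 14 and builds the ring stepwise. Amidine formation with commercial ethyl 2-ethoxy-2-iminoacetate should give ethyl 2-({5-[(2-hydroxy-3,4,5-trimethoxyphenyl)methyl]-4-[(4-methoxyphenyl)methyl]-1-methyl-1H-imidazol-2-yl}amino)-2-iminoacetate F4. Carbamoylation of the free amidine nitrogen with N-methyl-1H-imidazole-1-carboxamide (a methyl isocyanate equivalent) and base-induced ring closure onto the ester, with a mild methanolysis to free any carbamoylated phenol, returns at 18.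

**Step 3.** Most likely failure: self-condensation of the free α-aminoketone and enolisation of the benzylic ketone in hot aqueous medium before guanylation. The fallback sets out from 5. After Boc removal to 7, guanylation with N,N'-di-Boc-N''-triflylguanidine and Et3N in CH2Cl2 at room temperature should give N,N'-bis(tert-butoxycarbonyl)-N''-[3-(4-methoxyphenyl)-2-oxopropyl]-N''-methylguanidine F5. Trifluoroacetic acid then removes both carbamates and triggers the intramolecular cyclodehydration, returning at 9.

## Further compounds

F1 | step 4 | 2-hydroxy-3,4,5-trimethoxybenzaldehyde | COc1cc(C=O)c(O)c(OC)c1OC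
F2 | step 4 | {2-amino-4-[(4-methoxyphenyl)methyl]-1-methyl-1H-imidazol-5-yl}(2-hydroxy-3,4,5-trimethoxyphenyl)methanol (racemic) | COc1ccc(Cc2nc(N)n(C)c2C(O)c2cc(OC)c(OC)c(OC)c2O)cc1
F3 | step 6 | 4-({5-[(3,3,4,5-tetramethoxy-6-oxocyclohexa-1,4-dien-1-yl)methyl]-4-[(4-methoxyphenyl)methyl]-1-methyl-1H-imidazol-2-yl}amino)-1-methyl-1H-imidazole-2,5-dione | COc1ccc(Cc2nc(NC3=NC(=O)N(C)C3=O)n(C)c2CC2=CC(OC)(OC)C(OC)=C(OC)C2=O)cc1
F4 | step 5 | ethyl 2-({5-[(2-hydroxy-3,4,5-trimethoxyphenyl)methyl]-4-[(4-methoxyphenyl)methyl]-1-methyl-1H-imidazol-2-yl}amino)-2-iminoacetate | CCOC(=O)C(=N)Nc1nc(Cc2ccc(OC)cc2)c(Cc2cc(OC)c(OC)c(OC)c2O)n1C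
F5 | step 3 | N,N'-bis(tert-butoxycarbonyl)-N''-[3-(4-methoxyphenyl)-2-oxopropyl]-N''-methylguanidine | COc1ccc(CC(=O)CN(C)C(=NC(=O)OC(C)(C)C)NC(=O)OC(C)(C)C)cc1
A1 | alternative 1 | N-(tert-butoxycarbonyl)-N-methyl-3-(2,3,4,5-tetramethoxyphenyl)alanine (racemic) | CN(C(Cc1cc(OC)c(OC)c(OC)c1OC)C(=O)O)C(=O)OC(C)(C)C
A2 | alternative 1 | 4-[(4-methoxyphenyl)methyl]-1-methyl-5-[(2,3,4,5-tetramethoxyphenyl)methyl]-1H-imidazol-2-amine | COc1ccc(Cc2nc(N)n(C)c2Cc2cc(OC)c(OC)c(OC)c2OC)cc1
A3 | alternative 1 | 4-({4-[(4-methoxyphenyl)methyl]-1-methyl-5-[(2,3,4,5-tetramethoxyphenyl)methyl]-1H-imidazol-2-yl}amino)-1-methyl-1H-imidazole-2,5-dione | COc1ccc(Cc2nc(NC3=NC(=O)N(C)C3=O)n(C)c2Cc2cc(OC)c(OC)c(OC)c2OC)cc1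
A4 | alternative 2 | 2-(2,3,4,5-tetramethoxyphenyl)acetaldehyde | COc1cc(CC=O)c(OC)c(OC)c1OC
A5 | alternative 2 | 4-(4-methoxyphenyl)-N-methyl-N-(prop-2-en-1-yl)-1-(2,3,4,5-tetramethoxyphenyl)but-3-yn-2-amine (racemic) | C=CCN(C)C(Cc1cc(OC)c(OC)c(OC)c1OC)C#Cc1ccc(OC)cc1
A6 | alternative 3 | 2-{4-[(4-methoxyphenyl)methyl]-1-methyl-2-[(1-methyl-2,5-dioxo-2,5-dihydro-1H-imidazol-4-yl)amino]-1H-imidazol-5-yl}acetic acid | COc1ccc(Cc2nc(NC3=NC(=O)N(C)C3=O)n(C)c2CC(=O)O)cc1
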